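**Plan**
- Feature: ring A (C4a–C8a) alternates three carbons of different kind (C4a acyl, C6 prenyl, C8 vinyl) with three oxygens of different fate (O5 free OH, O7 pyran oxygen, O8a = O1 of the pyranone). This pattern maps onto a ketene C=O, an ynol ether and an enol ether.
- Retrosynthesis: cut the three O–Si bonds; open ring C at O1–C2 (phenoxide displacing chloride on a 2-chlorobenzofuran) and at C4–C4a (aryllithium + aldehyde, then oxidation); open the pyran ring at O7–C and C8–C (prenal); open ring A at C6–C7, C4a–C5 and C7–C8 (3-ethoxycyclobutenone + prenylated siloxyalkyne).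
- Forward: ring A (step 4), pyran ring (step 5), C4a bromide (step 6). Ring B with its furan ring is made separately as a 2-chlorobenzofuran-3-carbaldehyde (steps 7–10). Union at C4 (steps 11, 12), ring C (step 13), desilylation (step 14).
- Stereochemistry: the target has no stereocentre and no stereogenic double bond. Only regiochemistry is needed; it is set by the polarity of the ketene/ynol ether cycloaddition and kept by the three different oxygen masks (O7–H, O5–TIPS, O8a–Et).

Key step: step 4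

Assumption: the target is achiral, so the "single enantiomer" requirement is met trivially; the racemic carbinol 28 and the transient sp3 centre of 12 are erased within the route. Ethoxyacetylene (hexane solution), ethynylmagnesium bromide (THF solution) and 2-bromo-4,5-dimethoxyphenylacetic acid are taken as commercial.

**Step 1**
Reactants: 1 acetone; 2 ethoxyacetylene
Product: 4 3-ethoxycyclobut-2-en-1-one, via ketene 3 (not isolated)
Conditions: acetone vapour over a glowing Ni–Cr filament (ketene lamp); ketene stream into 2, CH2Cl2, 0 °C → rt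
Reagents that add atoms: none
Why: Thermal [2+2] cycloaddition of ketene with the electron-rich ynol ether is regiospecific (alkyne CH carbon to the ketene carbonyl carbon) and gives the vinylogous-ester cyclobutenone directly.

**Step 2**
Reactants: 5 prenyl bromide (1-bromo-3-methylbut-2-ene); 6 ethynylmagnesium bromide
Product: 7 5-methylhex-4-en-1-yne
Conditions: CuCl (5 mol %), THF, 0 → 40 °C
Reagents that add atoms: none
Why: Copper-catalysed coupling of an alkynyl Grignard reagent with a primary allylic bromide should occur at the unhindered CH2 terminus (SN2) and give the skipped enyne.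

**Step 3**
Reactants: 7 5-methylhex-4-en-1-yne
Product: 10 5-methyl-1-(triisopropylsilyloxy)hex-4-en-1-yne, via lithium 5-methylhex-4-en-1-yn-1-ide 8 (not isolated), via lithium 5-methylhex-4-en-1-yn-1-olate 9 (not isolated)
Conditions: LiHMDS (2 equiv), THF, −78 °C; t-BuOOH, −78 → 0 °C; TIPSOTf, −78 °C
Reagents that add atoms: tert-butyl hydroperoxide, CC(C)(C)OO; triisopropylsilyl triflate, CC(C)[Si](OS(=O)(=O)C(F)(F)F)(C(C)C)C(C)C
Why: Oxidation of the lithium acetylide with lithium tert-butyl peroxide gives the lithium ynolate, which the hard, bulky silyl triflate traps on oxygen (standard siloxyalkyne preparation).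

**Step 4**
Reactants: 4 3-ethoxycyclobut-2-en-1-one; 10 5-methyl-1-(triisopropylsilyloxy)hex-4-en-1-yne
Product: 15 5-ethoxy-2-(3-methylbut-2-en-1-yl)-3-(triisopropylsilyloxy)phenol, via 3-ethoxybuta-1,3-dien-1-one 11 (not isolated), via 4-(1-ethoxyvinyl)-2-(3-methylbut-2-en-1-yl)-3-(triisopropylsilyloxy)cyclobut-2-en-1-one 12 (not isolated), via (3E)-5-ethoxy-2-(3-methylbut-2-en-1-yl)-3-(triisopropylsilyloxy)hexa-1,3,5-trien-1-one 13 (not isolated), via 5-ethoxy-2-(3-methylbut-2-en-1-yl)-3-(triisopropylsilyloxy)cyclohexa-2,4-dien-1-one 14 (not isolated)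
Conditions: PhMe (0.5 M), sealed tube, 80 → 110 °C
Reagents that add atoms: none
Why: Heat opens cyclobutenone 4 by 4π electrocyclic ring opening (breaking C7–C8) to ethoxyvinylketene 11, whose ketene C=C adds ynol ether 10 in a regiospecific [2+2], the nucleophilic prenyl-bearing alkyne carbon bonding to the ketene carbonyl carbon (C6–C7) and the silyloxy carbon to the ketene α-carbon (C4a–C5). The 4-vinylcyclobutenone 12 opens again (4π) to dienylketene 13, and ring A closes by thermal 6π electrocyclisation (re-forming C7–C8) to dienone 14, which tautomerises to phenol 15. The closest known reaction is the Danheiser benzannulation of cyclobutenones with siloxyalkynes to monosilylated resorcinols, extended here only by the 3-alkoxy substituent that supplies the third oxygen. No stereocentre survives, since the sp3 carbon of 12 is erased on aromatisation. The step needs regiocontrol and chemoselectivity: the matched polarity of ketene and ynol ether places prenyl between the new OH (O7) and OTIPS (O5) with ethoxy para to prenyl, and the prenyl alkene is far less reactive towards the ketene than the ynol ether and cannot reach it intramolecularly.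

**Step 5**
Reactants: 15 5-ethoxy-2-(3-methylbut-2-en-1-yl)-3-(triisopropylsilyloxy)phenol; 16 3-methylbut-2-enal (prenal)
Product: 18 5-ethoxy-2,2-dimethyl-8-(3-methylbut-2-en-1-yl)-7-(triisopropylsilyloxy)-2H-chromene, via 5-ethoxy-6-(3-methylbut-2-en-1-ylidene)-2-(3-methylbut-2-en-1-yl)-3-(triisopropylsilyloxy)cyclohexa-2,4-dien-1-one 17 (not isolated)
Conditions: ethylenediammonium diacetate (10 mol %), PhMe, 80–110 °C
Reagents that add atoms: none
Why: Amine-salt-catalysed condensation of the enal at C8, the only free position ortho to O7–H, gives an o-quinone methide that closes by oxa-6π electrocyclisation to the 2,2-dimethyl-2H-chromene, whereas attack at the para position (C4a) cannot cyclise and should revert.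

**Step 6**
Reactants: 18 5-ethoxy-2,2-dimethyl-8-(3-methylbut-2-en-1-yl)-7-(triisopropylsilyloxy)-2H-chromene
Product: 19 6-bromo-5-ethoxy-2,2-dimethyl-8-(3-methylbut-2-en-1-yl)-7-(triisopropylsilyloxy)-2H-chromene
Conditions: NBS (1.0 equiv), MeCN, −30 °C, dark
Reagents that add atoms: N-bromosuccinimide, O=C1CCC(=O)N1Br
Why: Electrophilic aromatic bromination at the single remaining ring C–H (C4a), which is activated by three oxygens, should outrun ionic addition to the alkenes in a dry medium that offers no nucleophile to capture a bromonium ion.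

**Step 7**
Reactants: 20 2-bromo-4,5-dimethoxyphenylacetic acid
Product: 22 5,6-dimethoxybenzofuran-2(3H)-one, via (2-hydroxy-4,5-dimethoxyphenyl)acetic acid 21 (not isolated)
Conditions: Pd2(dba)3 (2 mol %), t-BuXPhos (8 mol %), KOH (4 equiv), dioxane/H2O, 100 °C; then 2 M HCl, 60 °C
Reagents that add atoms: potassium hydroxide, [K+].[OH-]
Why: Palladium-catalysed hydroxylation of the aryl bromide with hydroxide gives the 2-hydroxyphenylacetic acid, which lactonises to the five-membered aryl lactone on acidification.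

**Step 8**
Reactants: 22 5,6-dimethoxybenzofuran-2(3H)-one
Product: 23 5,6-dihydroxybenzofuran-2(3H)-one
Conditions: BBr3 (3 equiv), CH2Cl2, −78 °C → rt; H2O
Reagents that add atoms: none
Why: Lewis-acid O-demethylation of aryl methyl ethers with BBr3 is standard, and any ring-opened hydroxy acid re-lactonises on acidic work-up.

**Step 9**
Reactants: 23 5,6-dihydroxybenzofuran-2(3H)-one
Product: 24 5,6-bis(triisopropylsilyloxy)benzofuran-2(3H)-one
Conditions: TIPSCl (2.4 equiv), imidazole, DMAP (cat.), DMF, rt → 40 °C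
Reagents that add atoms: triisopropylsilyl chloride, CC(C)[Si](Cl)(C(C)C)C(C)C
Why: Standard phenol silylation; TIPS is chosen so that the catechol survives the Vilsmeier, organolithium and BCl3 steps and is unmasked together with O5 at the end.

**Step 10**
Reactants: 24 5,6-bis(triisopropylsilyloxy)benzofuran-2(3H)-one
Product: 26 2-chloro-5,6-bis(triisopropylsilyloxy)benzofuran-3-carbaldehyde, via N-{[2-chloro-5,6-bis(triisopropylsilyloxy)benzofuran-3-yl]methylidene}-N-methylmethanaminium chloride 25 (not isolated)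
Conditions: POCl3 (3 equiv), DMF, 0 → 70 °C; then ice/H2O
Reagents that add atoms: N,N-dimethylformamide, CN(C)C=O; phosphoryl chloride, O=P(Cl)(Cl)Cl; water, O
Why: Vilsmeier–Haack–Arnold reaction of the lactone: formylation of the active methylene (C3) and chlorination of the lactone carbonyl give the aromatic 2-chloro-3-formylbenzofuran, as for oxindoles and 2-coumaranones.

**Step 11**
Reactants: 19 6-bromo-5-ethoxy-2,2-dimethyl-8-(3-methylbut-2-en-1-yl)-7-(triisopropylsilyloxy)-2H-chromene; 26 2-chloro-5,6-bis(triisopropylsilyloxy)benzofuran-3-carbaldehyde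
Product: 28 [2-chloro-5,6-bis(triisopropylsilyloxy)benzofuran-3-yl][5-ethoxy-2,2-dimethyl-8-(3-methylbut-2-en-1-yl)-7-(triisopropylsilyloxy)-2H-chromen-6-yl]methanol (racemic), via [5-ethoxy-2,2-dimethyl-8-(3-methylbut-2-en-1-yl)-7-(triisopropylsilyloxy)-2H-chromen-6-yl]lithium 27 (not isolated)
Conditions: n-BuLi (1.05 equiv), THF, −78 °C; 26, −78 °C; AcOH in THF, −78 °C
Reagents that add atoms: none
Why: Bromine–lithium exchange and 1,2-addition of the aryllithium to the aldehyde form the C4–C4a bond, the bulky TIPS group and the cold acidic quench holding back O→C and O→O silyl shifts; the new carbinol centre is racemic and is removed in step 12.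

**Step 12**
Reactants: 28 the racemic diaryl carbinol
Product: 29 [2-chloro-5,6-bis(triisopropylsilyloxy)benzofuran-3-yl][5-ethoxy-2,2-dimethyl-8-(3-methylbut-2-en-1-yl)-7-(triisopropylsilyloxy)-2H-chromen-6-yl]methanone
Conditions: Dess–Martin periodinane, pyridine, CH2Cl2, 0 °C → rt
Reagents that add atoms: none
Why: Dess–Martin oxidation of a doubly benzylic secondary alcohol under buffered, non-acidic conditions that leave alkenes and silyl ethers untouched.

**Step 13**
Reactants: 29 the diaryl ketone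
Product: 32 5,4',5'-tris-O-(triisopropylsilyl)euchretin G, via dichloro{[6-(2-chloro-5,6-bis(triisopropylsilyloxy)benzofuran-3-carbonyl)-2,2-dimethyl-8-(3-methylbut-2-en-1-yl)-7-(triisopropylsilyloxy)-2H-chromen-5-yl]oxy}borane 30 (not isolated), via [2-chloro-5,6-bis(triisopropylsilyloxy)benzofuran-3-yl][5-hydroxy-2,2-dimethyl-8-(3-methylbut-2-en-1-yl)-7-(triisopropylsilyloxy)-2H-chromen-6-yl]methanone 31 (not isolated)
Conditions: BCl3 (2 equiv), 2,6-di-tert-butyl-4-methylpyridine (0.2 equiv), CH2Cl2, −78 → −20 °C; then MeOH, Et3N (excess), −78 °C → rt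
Reagents that add atoms: none
Why: BCl3 chelates the ketone and the alkyl ether oxygen (silyl ether oxygens are much poorer donors, and with no free OH present no protic acid is formed) and cleaves the peri O-ethyl group, after which the freed O8a phenoxide displaces chloride at C2 of the vinylogous acyl chloride by intramolecular addition–elimination (six-membered closure, as in chromone and xanthone syntheses) to form ring C; with O5 still silylated only the angular, 6-prenyl isomer can form.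

**Step 14**
Reactants: 32 5,4',5'-tris-O-(triisopropylsilyl)euchretin G
Product: 33 euchretin G
Conditions: TBAF (3.3 equiv), AcOH (3.3 equiv), THF, 0 °C
Reagents that add atoms: none
Why: Fluoride cleavage of the three aryl TIPS ethers, buffered with acetic acid to protect the catechol from autoxidation and the ketene-acetal carbon C2 from base.

**Compound list**
1 | acetone | CC(C)=O | starting material
2 | ethoxyacetylene | CCOC#C | starting material
3 | ketene | C=C=O | intermediate
4 | 3-ethoxycyclobut-2-en-1-one | CCOC1=CC(=O)C1 | intermediate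
5 | prenyl bromide (1-bromo-3-methylbut-2-ene) | CC(C)=CCBr | starting material
6 | ethynylmagnesium bromide | C#C[Mg]Br | starting material
7 | 5-methylhex-4-en-1-yne | CC(C)=CCC#C | intermediate
8 | lithium 5-methylhex-4-en-1-yn-1-ide | CC(C)=CCC#C[Li] | intermediate
9 | lithium 5-methylhex-4-en-1-yn-1-olate | CC(C)=CCC#CO[Li] | intermediate
10 | 5-methyl-1-(triisopropylsilyloxy)hex-4-en-1-yne | CC(C)=CCC#CO[Si](C(C)C)(C(C)C)C(C)C | intermediate
11 | 3-ethoxybuta-1,3-dien-1-one | C=C(OCC)C=C=O | intermediate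
12 | 4-(1-ethoxyvinyl)-2-(3-methylbut-2-en-1-yl)-3-(triisopropylsilyloxy)cyclobut-2-en-1-one (racemic) | O=C1C(CC=C(C)C)=C(O[Si](C(C)C)(C(C)C)C(C)C)C1C(=C)OCC | intermediate
13 | (3E)-5-ethoxy-2-(3-methylbut-2-en-1-yl)-3-(triisopropylsilyloxy)hexa-1,3,5-trien-1-one | O=C=C(CC=C(C)C)/C(O[Si](C(C)C)(C(C)C)C(C)C)=C\C(=C)OCC | intermediate
14 | 5-ethoxy-2-(3-methylbut-2-en-1-yl)-3-(triisopropylsilyloxy)cyclohexa-2,4-dien-1-one | O=C1CC(OCC)=CC(O[Si](C(C)C)(C(C)C)C(C)C)=C1CC=C(C)C | intermediate
15 | 5-ethoxy-2-(3-methylbut-2-en-1-yl)-3-(triisopropylsilyloxy)phenol | CCOc1cc(O)c(CC=C(C)C)c(O[Si](C(C)C)(C(C)C)C(C)C)c1 | intermediate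
16 | 3-methylbut-2-enal (prenal) | CC(C)=CC=O | starting material
17 | 5-ethoxy-6-(3-methylbut-2-en-1-ylidene)-2-(3-methylbut-2-en-1-yl)-3-(triisopropylsilyloxy)cyclohexa-2,4-dien-1-one (exocyclic alkene geometry not defined) | O=C1C(CC=C(C)C)=C(O[Si](C(C)C)(C(C)C)C(C)C)C=C(OCC)C1=CC=C(C)C | intermediate
18 | 5-ethoxy-2,2-dimethyl-8-(3-methylbut-2-en-1-yl)-7-(triisopropylsilyloxy)-2H-chromene | CCOc1cc(O[Si](C(C)C)(C(C)C)C(C)C)c(CC=C(C)C)c2c1C=CC(C)(C)O2 | intermediate
19 | 6-bromo-5-ethoxy-2,2-dimethyl-8-(3-methylbut-2-en-1-yl)-7-(triisopropylsilyloxy)-2H-chromene | CCOc1c(Br)c(O[Si](C(C)C)(C(C)C)C(C)C)c(CC=C(C)C)c2c1C=CC(C)(C)O2 | intermediate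
20 | 2-bromo-4,5-dimethoxyphenylacetic acid | COc1cc(Br)c(CC(=O)O)cc1OC | starting material
21 | (2-hydroxy-4,5-dimethoxyphenyl)acetic acid | COc1cc(O)c(CC(=O)O)cc1OC | intermediate
22 | 5,6-dimethoxybenzofuran-2(3H)-one | COc1cc2OC(=O)Cc2cc1OC | intermediate
23 | 5,6-dihydroxybenzofuran-2(3H)-one | Oc1cc2OC(=O)Cc2cc1O | intermediate
24 | 5,6-bis(triisopropylsilyloxy)benzofuran-2(3H)-one | CC(C)[Si](Oc1cc2OC(=O)Cc2cc1O[Si](C(C)C)(C(C)C)C(C)C)(C(C)C)C(C)C | intermediate
25 | N-{[2-chloro-5,6-bis(triisopropylsilyloxy)benzofuran-3-yl]methylidene}-N-methylmethanaminium chloride | C[N+](C)=Cc1c(Cl)oc2cc(O[Si](C(C)C)(C(C)C)C(C)C)c(O[Si](C(C)C)(C(C)C)C(C)C)cc12.[Cl-] | intermediate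
26 | 2-chloro-5,6-bis(triisopropylsilyloxy)benzofuran-3-carbaldehyde | O=Cc1c(Cl)oc2cc(O[Si](C(C)C)(C(C)C)C(C)C)c(O[Si](C(C)C)(C(C)C)C(C)C)cc12 | intermediate
27 | [5-ethoxy-2,2-dimethyl-8-(3-methylbut-2-en-1-yl)-7-(triisopropylsilyloxy)-2H-chromen-6-yl]lithium | CCOc1c([Li])c(O[Si](C(C)C)(C(C)C)C(C)C)c(CC=C(C)C)c2c1C=CC(C)(C)O2 | intermediate
28 | [2-chloro-5,6-bis(triisopropylsilyloxy)benzofuran-3-yl][5-ethoxy-2,2-dimethyl-8-(3-methylbut-2-en-1-yl)-7-(triisopropylsilyloxy)-2H-chromen-6-yl]methanol (racemic) | CCOc1c(C(O)c3c(Cl)oc4cc(O[Si](C(C)C)(C(C)C)C(C)C)c(O[Si](C(C)C)(C(C)C)C(C)C)cc34)c(O[Si](C(C)C)(C(C)C)C(C)C)c(CC=C(C)C)c2c1C=CC(C)(C)O2 | intermediate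
29 | [2-chloro-5,6-bis(triisopropylsilyloxy)benzofuran-3-yl][5-ethoxy-2,2-dimethyl-8-(3-methylbut-2-en-1-yl)-7-(triisopropylsilyloxy)-2H-chromen-6-yl]methanone | CCOc1c(C(=O)c3c(Cl)oc4cc(O[Si](C(C)C)(C(C)C)C(C)C)c(O[Si](C(C)C)(C(C)C)C(C)C)cc34)c(O[Si](C(C)C)(C(C)C)C(C)C)c(CC=C(C)C)c2c1C=CC(C)(C)O2 | intermediate
30 | dichloro{[6-(2-chloro-5,6-bis(triisopropylsilyloxy)benzofuran-3-carbonyl)-2,2-dimethyl-8-(3-methylbut-2-en-1-yl)-7-(triisopropylsilyloxy)-2H-chromen-5-yl]oxy}borane | ClB(Cl)Oc1c(C(=O)c3c(Cl)oc4cc(O[Si](C(C)C)(C(C)C)C(C)C)c(O[Si](C(C)C)(C(C)C)C(C)C)cc34)c(O[Si](C(C)C)(C(C)C)C(C)C)c(CC=C(C)C)c2c1C=CC(C)(C)O2 | intermediate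
31 | [2-chloro-5,6-bis(triisopropylsilyloxy)benzofuran-3-yl][5-hydroxy-2,2-dimethyl-8-(3-methylbut-2-en-1-yl)-7-(triisopropylsilyloxy)-2H-chromen-6-yl]methanone | Oc1c(C(=O)c3c(Cl)oc4cc(O[Si](C(C)C)(C(C)C)C(C)C)c(O[Si](C(C)C)(C(C)C)C(C)C)cc34)c(O[Si](C(C)C)(C(C)C)C(C)C)c(CC=C(C)C)c2c1C=CC(C)(C)O2 | intermediate
32 | 5,4',5'-tris-O-(triisopropylsilyl)euchretin G | CC(C)=CCc1c2c(c3oc4oc5cc(O[Si](C(C)C)(C(C)C)C(C)C)c(O[Si](C(C)C)(C(C)C)C(C)C)cc5c4c(=O)c3c1O[Si](C(C)C)(C(C)C)C(C)C)C=CC(C)(C)O2 | intermediate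
33 | euchretin G | CC(C)=CCc1c2c(c3oc4oc5cc(O)c(O)cc5c4c(=O)c3c1O)C=CC(C)(C)O2 | target

**Step count**
Total: 14 steps. Longest linear sequence: 9 steps (steps 2, 3, 4, 5, 6, 11, 12, 13, 14, from prenyl bromide).

**Steps most likely to fail, with fallbacks**

Step 4. The donor-substituted cyclobutenone may open only slowly, so that the siloxyalkyne undergoes 1,3-silyl shift to a silylketene or the vinylketene dimerises before it is trapped. The fallback generates the same vinylketene at room temperature by a photochemical Wolff rearrangement and sets out from 10. Ethyl vinyl ether is lithiated (t-BuLi, THF) and acylated with N-methoxy-N-methylacetamide to give 3-ethoxybut-3-en-2-one F1. Detrifluoroacetylative diazo transfer (LiHMDS, 2,2,2-trifluoroethyl trifluoroacetate; then MsN3, Et3N) gives 1-diazo-3-ethoxybut-3-en-2-one F2. Irradiation of F2 with 10 (CH2Cl2, rt) should give ketene 11 and from it cyclobutenone 12, which is then warmed in toluene. The route is rejoined at 15.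

Step 6. Bromine may attack the chromene and prenyl double bonds instead of the hindered ring carbon. The fallback reverses the polarity of the union and sets out from 18. Vilsmeier–Haack formylation (POCl3, DMF, 0 °C → rt; aqueous work-up), whose chloroiminium electrophile should leave the alkenes alone, gives 5-ethoxy-2,2-dimethyl-8-(3-methylbut-2-en-1-yl)-7-(triisopropylsilyloxy)-2H-chromene-6-carbaldehyde F3. Aldol addition of the lithium enolate of lactone 24 (LiHMDS, THF, −78 °C) gives the β-hydroxy lactone 3-{[5-ethoxy-2,2-dimethyl-8-(3-methylbut-2-en-1-yl)-7-(triisopropylsilyloxy)-2H-chromen-6-yl](hydroxy)methyl}-5,6-bis(triisopropylsilyloxy)benzofuran-2(3H)-one F4 as a diastereomer mixture. Dess–Martin oxidation gives the enolised 3-aroyl lactone 3-[5-ethoxy-2,2-dimethyl-8-(3-methylbut-2-en-1-yl)-7-(triisopropylsilyloxy)-2H-chromene-6-carbonyl]-5,6-bis(triisopropylsilyloxy)benzofuran-2(3H)-one F5. Oxalyl chloride with catalytic DMF converts this vinylogous acid into the vinylogous acid chloride. The route is rejoined at 29, and steps 10–12 are bypassed.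

Step 13. The O5 silyl group may be lost, or the alkenes damaged, during Lewis-acid de-ethylation; both peri-oxygens would then be free and the ring closure would lose its regiochemistry. The fallback changes the O8a mask to one that falls under mild protic conditions and sets out from 4. Aqueous acid hydrolysis gives cyclobutane-1,3-dione F6, and MOMCl/i-Pr2NEt gives 3-(methoxymethoxy)cyclobut-2-en-1-one F7. F7 is carried through the sequence of steps 4–6, 11 and 12 in place of 4:
- benzannulation with 10 gives 5-(methoxymethoxy)-2-(3-methylbut-2-en-1-yl)-3-(triisopropylsilyloxy)phenol F8;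
- chromenylation with prenal gives 5-(methoxymethoxy)-2,2-dimethyl-8-(3-methylbut-2-en-1-yl)-7-(triisopropylsilyloxy)-2H-chromene F9;
- bromination gives 6-bromo-5-(methoxymethoxy)-2,2-dimethyl-8-(3-methylbut-2-en-1-yl)-7-(triisopropylsilyloxy)-2H-chromene F10;
- lithiation and addition to 26 give the racemic carbinol [2-chloro-5,6-bis(triisopropylsilyloxy)benzofuran-3-yl][5-(methoxymethoxy)-2,2-dimethyl-8-(3-methylbut-2-en-1-yl)-7-(triisopropylsilyloxy)-2H-chromen-6-yl]methanol F11;
- oxidation gives the ketone [2-chloro-5,6-bis(triisopropylsilyloxy)benzofuran-3-yl][5-(methoxymethoxy)-2,2-dimethyl-8-(3-methylbut-2-en-1-yl)-7-(triisopropylsilyloxy)-2H-chromen-6-yl]methanone F12.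

Catalytic HCl in MeOH at 0 °C should remove the MOM group ortho to the ketone without touching the aryl TIPS ethers. The route is rejoined at 31, which closes to 32 with Et3N as in step 13.

**Further compounds**
F1 | step 4 | 3-ethoxybut-3-en-2-one | C=C(OCC)C(C)=O
F2 | step 4 | 1-diazo-3-ethoxybut-3-en-2-one | C=C(OCC)C(=O)C=[N+]=[N-]
F3 | step 6 | 5-ethoxy-2,2-dimethyl-8-(3-methylbut-2-en-1-yl)-7-(triisopropylsilyloxy)-2H-chromene-6-carbaldehyde | CCOc1c(C=O)c(O[Si](C(C)C)(C(C)C)C(C)C)c(CC=C(C)C)c2c1C=CC(C)(C)O2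
F4 | step 6 | 3-{[5-ethoxy-2,2-dimethyl-8-(3-methylbut-2-en-1-yl)-7-(triisopropylsilyloxy)-2H-chromen-6-yl](hydroxy)methyl}-5,6-bis(triisopropylsilyloxy)benzofuran-2(3H)-one (diastereomer mixture, racemic) | CCOc1c(C(O)C3C(=O)Oc4cc(O[Si](C(C)C)(C(C)C)C(C)C)c(O[Si](C(C)C)(C(C)C)C(C)C)cc34)c(O[Si](C(C)C)(C(C)C)C(C)C)c(CC=C(C)C)c2c1C=CC(C)(C)O2
F5 | step 6 | 3-[5-ethoxy-2,2-dimethyl-8-(3-methylbut-2-en-1-yl)-7-(triisopropylsilyloxy)-2H-chromene-6-carbonyl]-5,6-bis(triisopropylsilyloxy)benzofuran-2(3H)-one (keto form drawn; enolised) | CCOc1c(C(=O)C3C(=O)Oc4cc(O[Si](C(C)C)(C(C)C)C(C)C)c(O[Si](C(C)C)(C(C)C)C(C)C)cc34)c(O[Si](C(C)C)(C(C)C)C(C)C)c(CC=C(C)C)c2c1C=CC(C)(C)O2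
F6 | step 13 | cyclobutane-1,3-dione | O=C1CC(=O)C1
F7 | step 13 | 3-(methoxymethoxy)cyclobut-2-en-1-one | COCOC1=CC(=O)C1
F8 | step 13 | 5-(methoxymethoxy)-2-(3-methylbut-2-en-1-yl)-3-(triisopropylsilyloxy)phenol | COCOc1cc(O)c(CC=C(C)C)c(O[Si](C(C)C)(C(C)C)C(C)C)c1
F9 | step 13 | 5-(methoxymethoxy)-2,2-dimethyl-8-(3-methylbut-2-en-1-yl)-7-(triisopropylsilyloxy)-2H-chromene | COCOc1cc(O[Si](C(C)C)(C(C)C)C(C)C)c(CC=C(C)C)c2c1C=CC(C)(C)O2
F10 | step 13 | 6-bromo-5-(methoxymethoxy)-2,2-dimethyl-8-(3-methylbut-2-en-1-yl)-7-(triisopropylsilyloxy)-2H-chromene | COCOc1c(Br)c(O[Si](C(C)C)(C(C)C)C(C)C)c(CC=C(C)C)c2c1C=CC(C)(C)O2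
F11 | step 13 | [2-chloro-5,6-bis(triisopropylsilyloxy)benzofuran-3-yl][5-(methoxymethoxy)-2,2-dimethyl-8-(3-methylbut-2-en-1-yl)-7-(triisopropylsilyloxy)-2H-chromen-6-yl]methanol (racemic) | COCOc1c(C(O)c3c(Cl)oc4cc(O[Si](C(C)C)(C(C)C)C(C)C)c(O[Si](C(C)C)(C(C)C)C(C)C)cc34)c(O[Si](C(C)C)(C(C)C)C(C)C)c(CC=C(C)C)c2c1C=CC(C)(C)O2
F12 | step 13 | [2-chloro-5,6-bis(triisopropylsilyloxy)benzofuran-3-yl][5-(methoxymethoxy)-2,2-dimethyl-8-(3-methylbut-2-en-1-yl)-7-(triisopropylsilyloxy)-2H-chromen-6-yl]methanone | COCOc1c(C(=O)c3c(Cl)oc4cc(O[Si](C(C)C)(C(C)C)C(C)C)c(O[Si](C(C)C)(C(C)C)C(C)C)cc34)c(O[Si](C(C)C)(C(C)C)C(C)C)c(CC=C(C)C)c2c1C=CC(C)(C)O2
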